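The numbers in the tables stem from a simulated flask for an exercise, and the scatter is random.

In a one-step world the rate of a flask is one curve in [Xa], and a flattening of that curve belongs to that step. I try a reading with two terms instead.

| setting | ochre | green | red | grey | violet |
|---|---|---|---|---|---|
| Xa | 250 mM | 100 mM | 380 mM | 250 mM | 500 mM |
| Xc | 2.50 mM | 2.50 mM | 2.50 mM | 3.70 mM | 1.30 mM |
| time |  |  |  |  | 32 min |

- ochre run (time / min: [Xa] / mM): 2.4: 239.8; 7.4: 219.2; 14: 196.5; 22: 168.0; 32: 136.5
- green run (time / min: [Xa] / mM): 2.4: 93.7; 7.4: 82.4; 14: 69.0; 22: 57.0; 32: 41.1
- red run (time / min: [Xa] / mM): 2.4: 368.2; 7.4: 345.8; 14: 313.6; 22: 280.9; 32: 236.3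
- grey run (time / min: [Xa] / mM): 2.4: 236.2; 7.4: 207.8; 14: 172.7; 22: 134.3; 32: 95.1

(standard deviation of a reading: 1 mM)

- Overall: Xa -> Xp, with Xc as catalyst.
- Constant volume, constant temperature.
- What is held in complexes is read along with the free species.
- An order is taken over about fifteen percent of the charge, up and down.

1. the power of [Xc] that the first rate follows, about the charge of the ochre run; measure it at two percent of Xa made into Xp
2. the power of [Xa] that the first rate follows, about the charge of the ochre run; measure it at two percent of Xa made into Xp (one fixed amount of Xp, the same in the runs compared)
3. the green run starts with 150 mM less of Xa than the ochre run, and with no Xp. Compared where both hold the same amount of Xa, once fifteen percent of what the green run was charged with has turned into Xp, is the green run faster, slower or alike (within a tenth)?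
4. Xa in the violet run at 32 min, as a share of the Xa charged

I start with two neighbours, ochre and red, which have the same [Xc] and differ in charge. Over 32 min the ochre run averages 3.55 mM/min at a mean [Xa] of 193 mM, and the red run averages 4.49 mM/min at 308 mM. The red rate is higher by a smaller factor than its [Xa]. I freeze what Xc does across these two charges as a constant rate and give the extra rate to an uncatalysed background reaction, first order in [Xa]. The slope, 0.00821 /min, is then the leak constant, the fraction of the Xa present that leaves per minute without Xc. The frozen part in the ochre run is what remains, 1.96 mM/min.

This says why the two end where they end. In this reading the leak takes the same fraction per minute from either charge, while over 32 min the frozen part takes a larger share of the ochre charge than of the red one, 25.1% against 16.5%. So at 32 min the ochre run reads 54.6% of its charge and the red run 62.2%.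

The grey run, after the leak is subtracted, has a frozen part of 3.42 mM/min, so that part follows [Xc] to the power 1.42. For the violet run this gives 0.773 mM/min. With the frozen part held constant, [Xa] plus 94.2 mM decays exponentially at the leak constant, and 72.5% of the charge remains at 32 min. The leak share of the rate, which I take as the order in [Xa] since the frozen part has order zero, is 0.512 at the ochre charge.

The forecast reads the flattening otherwise: “The rates fall smoothly with [Xa] and flatten at high charge, which looks like saturation.” It gives an order in [Xc] of 1 (0.9 to 1.08), an order in [Xa] of 0.43 (0.34 to 0.52), alike for the green comparison, and 83.2% (81.5% to 85%) for the violet run. That is more Xa left than my figure.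

The simulation gives 0.92, 0.47, alike and 76.3%.

    Xc + Xa ⇌ Xc.Xa, settled at all times (17.30 /M)
    Xc.Xa + Xc → Xp + 2 Xc (4470 /M/min)
    2 Xc ⇌ Xc2, settled at all times (2650 /M)
    Xa → Xp (0.006960 /min)

The violet run stands 6.9 percentage points below the forecast and 3.8 points above my figure. Without the step Xa -> Xp the violet run would keep 96.0%, and that step accounts for 83% of the Xa missing at 32 min. On the ochre run the leak share 0.512 stands beside a measured order in [Xa] of 0.47, and without that step the order falls to 0.060.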